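## Retrosynthetic overview

- **Last bond (C4–C19):** the tetrahydrofuran methyl acetal and the C4 quaternary centre come from a photochemical decarboxylative 5-exo radical cyclization of a C6 bis(carboxymethyl) acetal.
- **Ring D (C13–C16):** photoredox 5-exo cyclization of an α-bromo ketone onto the ring-C alkene.
- **Ring C and δ-lactone:** Diels–Alder of butadiene with a spiro 3-acyl-5,6-dihydropyran-2-one, itself made by Knoevenagel–lactonization of a β-hydroxy aldehyde.
- **Ring A (C5, C10):** Diels–Alder of a 2-siloxy diene from (R)-glyceraldehyde acetonide with an α-methylene dioxanone; the bought stereocentre is later excised as the C6 aldehyde.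
- **Order of ring formation:** A → δ-lactone → C → D → tetrahydrofuran acetal.

Atom labels C1–C20 are the ent-kaurane numbers of the target.

Assumption: in step 5 the s-cis-locked dienophile reacts carbonyl-exo and the diene is attacked anti to its allylic C–O bond; if the facial sense is the opposite, ent-5 (from L-ascorbic acid) is used instead.

Assumption: the 6-OMe anomer of the target (OMe exo, trans to C10) is the thermodynamic one.

## Route

**Step 1**
Reactants: 1, ethyl 2-(hydroxymethyl)prop-2-enoate
Product: 2, 2-(hydroxymethyl)prop-2-enoic acid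
Conditions: LiOH·H2O, THF/H2O, BHT, 0 °C; then aq. KHSO4
Reagents that add atoms: water/hydroxide, O
Why: Simple ester saponification gives the β-hydroxy acid needed for the dioxanone; no stereocentre.

**Step 2**
Reactants: 2; 3, 2-methoxypropene
Product: 4, 2,2-dimethyl-5-methylidene-1,3-dioxan-4-one
Conditions: PPTS (cat.), CH2Cl2, 4 Å MS, 0 °C → rt
Reagents that add atoms: none beyond 3 (supplies CMe2)
Why: Ketalization then lactonization of a β-hydroxy acid (1,3-dioxan-4-one formation) locks the acrylate s-cis and pre-differentiates the two future C10 arms (C=O becomes C9, CH2O becomes C20).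

**Step 3**
Reactants: 5, (R)-2,2-dimethyl-1,3-dioxolane-4-carbaldehyde (from D-mannitol); 6, 3-(triphenyl-λ5-phosphanylidene)butan-2-one
Product: 7, (S,E)-4-(2,2-dimethyl-1,3-dioxolan-4-yl)-3-methylbut-3-en-2-one
Conditions: CH2Cl2, rt
Reagents that add atoms: none beyond 5 and 6
Why: Wittig olefination with a stabilized ylide is E-selective and does not touch the bought stereocentre (the descriptor changes from R to S only through CIP priorities).

**Step 4**
Reactants: 7
Product: 8, (S,E)-2-(tert-butyldimethylsilyloxy)-3-methyl-4-(2,2-dimethyl-1,3-dioxolan-4-yl)buta-1,3-diene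
Conditions: TBSOTf, Et3N, CH2Cl2, −78 → 0 °C
Reagents that add atoms: TBSOTf, CC(C)(C)[Si](C)(C)OS(=O)(=O)C(F)(F)F
Why: Soft enolization of the methyl ketone gives the cross-conjugated 2-siloxy diene; no new stereocentre.

**Step 5**
Reactants: 4; 8
Product: 9, spiro adduct: 9-(TBSO)-3,3,8-trimethyl-7-[(4S)-2,2-dimethyl-1,3-dioxolan-4-yl]-2,4-dioxaspiro[5.5]undec-8-en-1-one, with C20H2O cis to the dioxolanyl on ring A (C5-H β)
Conditions: toluene, BHT, 90 °C, sealed tube
Reagents that add atoms: none beyond 4 and 8
Why: Diels–Alder reaction in which the siloxy group (para) and the C5 substituent (ortho) both direct C5–C10 bonding, the carbonyl-exo transition state typical of s-cis α-methylene lactones places C20H2O cis to C6, and attack anti to the allylic C–O of the A(1,3)-locked dioxolane sets C5, and through it C10.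

**Step 6**
Reactants: 9
Product: 10, the corresponding C3 enol triflate
Conditions: CsF, PhNTf2, DME, rt
Reagents that add atoms: PhNTf2, FC(F)(F)S(=O)(=O)N(c1ccccc1)S(=O)(=O)C(F)(F)F
Why: Fluoride unmasks the regiodefined enolate, which is O-triflated in situ (enol triflate formation); no stereocentre changes.

**Step 7**
Reactants: 10
Product: 11, 3,3,8-trimethyl-7-[(4S)-dioxolan-4-yl]-2,4-dioxaspiro[5.5]undec-8-en-1-one (C3=C4 alkene, C3–H)
Conditions: Pd(OAc)2, PPh3, HCO2H, Bu3N, DMF, 60 °C
Reagents that add atoms: none
Why: Pd-catalysed formate reduction of the vinyl triflate removes the directing oxygen and leaves the C3=C4(Me) alkene in the position needed for step 15.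

**Step 8**
Reactants: 11
Product: 12, 1-(hydroxymethyl)-3-methyl-2-[(4S)-2,2-dimethyl-1,3-dioxolan-4-yl]cyclohex-3-ene-1-carbaldehyde (C20H2OH cis to C6, C9HO trans)
Conditions: DIBAL-H (1.1 equiv), CH2Cl2, −78 °C; Rochelle salt; brief SiO2/wet AcOH
Reagents that add atoms: none
Why: Half-reduction of the acyl ketal gives a lactol that collapses with loss of acetone to the β-hydroxy aldehyde, so the two C10 arms emerge already at the right oxidation levels.

**Step 9**
Reactants: 12; 13, methyl 3-oxopentanoate
Product: 14, 8-methyl-7-[(4S)-dioxolan-4-yl]-4-propanoyl-2-oxaspiro[5.5]undeca-4,8-dien-3-one (C7 lactone, C8=C9, C15 ketone)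
Conditions: piperidine/AcOH (10 mol%), toluene, 4 Å MS, 80 → 110 °C
Reagents that add atoms: none beyond 12 and 13
Why: Knoevenagel condensation followed by lactonization (the 3-acylcoumarin-type sequence) forms the δ-lactone and locks the doubly activated C8=C9 alkene geometry.

**Step 10**
Reactants: 14; 15, buta-1,3-diene
Product: 16, cis-fused Diels–Alder adduct (ring C with C12=C13; C8 quaternary; H9 on the same face as the C8 propanoyl)
Conditions: butadiene (excess), toluene, BHT, 110 °C, sealed tube
Reagents that add atoms: none beyond 14 and 15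
Why: Diels–Alder addition to the 2-acyl enoate occurs on the lactone face anti to the bulky C5 branch of the spiro centre, and suprafacial addition sets C8 and C9 (C7 and C10 cis).

**Step 11**
Reactants: 16
Product: 17, the C16 α-bromo ketone (epimer mixture at C16)
Conditions: LiHMDS, THF, −78 °C; then NBS
Reagents that add atoms: NBS, BrN1C(=O)CCC1=O
Why: C16 is the only enolizable position (C8 is quaternary), so enolate bromination is regiospecific.

**Step 12**
Reactants: 17
Product: 18, tetracyclic keto-lactone with the complete bicyclo[3.2.1]octane (C15 ketone, 16-methyl exo), ring-A alkene and dioxolane retained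
Conditions: [Ir(ppy)2(dtbbpy)]PF6 (1 mol%), Hantzsch ester, iPr2NEt, MeCN, blue LEDs, rt; then DBU (cat.)
Reagents that add atoms: none
Why: Photoredox reductive radical cyclization in which the α-keto radical adds 5-exo to C13 on the face of the axial acyl group (fixing C13), and C16 is equilibrated to the exo-methyl epimer.

**Step 13**
Reactants: 18
Product: 19, the C6 aldehyde (β,γ-unsaturated; C5 configuration retained)
Conditions: H5IO6, EtOAc, 0 °C → rt
Reagents that add atoms: none
Why: One-pot acetonide hydrolysis and glycol cleavage excises the control stereocentre and leaves C6 as the aldehyde.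

**Step 14**
Reactants: 19; 20, trimethylsilyl 2-(trimethylsilyloxy)acetate
Product: 21, C6 bis(carboxymethyl) acetal, used as its dipotassium salt
Conditions: 20 (2.5 equiv), TMSOTf (5 mol%), CH2Cl2, −78 °C; then aq. K2HPO4
Reagents that add atoms: none beyond 19 and 20
Why: Noyori acetalization is selective for the aldehyde over the hindered ketone, and the symmetric acetal creates no new stereocentre.

**Step 15**
Reactants: 21
Product: 22, ludongnin H
Conditions: Ir[dF(CF3)ppy]2(dtbbpy)PF6 (2 mol%), t-C12H25SH (5 mol%), DMSO (5 mM), blue LEDs, rt; then PPTS, MeOH, rt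
Reagents that add atoms: methanol, CO (OCH3 by acetal exchange)
Why: Proposed new method: photo-oxidation of one α-alkoxy carboxylate and loss of CO2 gives an acetal-tethered alkoxymethyl radical that adds 5-exo to the unactivated C3=C4 alkene on the face of C6, forming C4–C19 and the C4 quaternary centre with the ring cis-fused, then takes H from the thiol; the second arm is hydrodecarboxylated or exchanged to OMe and C6 equilibrates in PPTS/MeOH; the closest known reactions are photoredox decarboxylative α-oxy radical additions and tin-mediated Ueno–Stork/alkoxymethyl-radical cyclizations.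

## Compound list

1 | ethyl 2-(hydroxymethyl)prop-2-enoate | C=C(CO)C(=O)OCC | starting material
2 | 2-(hydroxymethyl)prop-2-enoic acid | C=C(CO)C(=O)O | intermediate
3 | 2-methoxypropene | COC(C)=C | starting material
4 | 2,2-dimethyl-5-methylidene-1,3-dioxan-4-one | C=C1COC(C)(C)OC1=O | intermediate
5 | (R)-2,2-dimethyl-1,3-dioxolane-4-carbaldehyde | O=C[C@H]1COC(C)(C)O1 | starting material
6 | 3-(triphenyl-λ5-phosphanylidene)butan-2-one | CC(=O)C(C)=P(c1ccccc1)(c1ccccc1)c1ccccc1 | starting material
7 | (S,E)-4-(2,2-dimethyl-1,3-dioxolan-4-yl)-3-methylbut-3-en-2-one | CC(=O)/C(C)=C/[C@H]1COC(C)(C)O1 | intermediate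
8 | (S,E)-2-(TBSO)-3-methyl-4-(2,2-dimethyl-1,3-dioxolan-4-yl)buta-1,3-diene | C=C(O[Si](C)(C)C(C)(C)C)/C(C)=C/[C@H]1COC(C)(C)O1 | intermediate
9 | spiro dioxanone silyl enol ether (ring A) | O=C1OC(C)(C)OC[C@]12CCC(O[Si](C)(C)C(C)(C)C)=C(C)[C@H]2[C@H]3COC(C)(C)O3 | intermediate
10 | C3 enol triflate | O=C1OC(C)(C)OC[C@]12CCC(OS(=O)(=O)C(F)(F)F)=C(C)[C@H]2[C@H]3COC(C)(C)O3 | intermediate
11 | spiro dioxanone, C3=C4 alkene | O=C1OC(C)(C)OC[C@]12CCC=C(C)[C@H]2[C@H]3COC(C)(C)O3 | intermediate
12 | ring-A β-hydroxy aldehyde | O=C[C@]1(CO)CCC=C(C)[C@H]1[C@H]2COC(C)(C)O2 | intermediate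
13 | methyl 3-oxopentanoate | CCC(=O)CC(=O)OC | starting material
14 | spiro 3-propanoyl-5,6-dihydropyran-2-one | CCC(=O)C1=C[C@]2(COC1=O)CCC=C(C)[C@H]2[C@H]3COC(C)(C)O3 | intermediate
15 | buta-1,3-diene | C=CC=C | starting material
16 | ring-C Diels–Alder adduct | CCC(=O)[C@]12CC=CC[C@H]1[C@]3(COC2=O)CCC=C(C)[C@H]3[C@H]4COC(C)(C)O4 | intermediate
17 | C16 α-bromo ketone | CC(Br)C(=O)[C@]12CC=CC[C@H]1[C@]3(COC2=O)CCC=C(C)[C@H]3[C@H]4COC(C)(C)O4 | intermediate
18 | bicyclo[3.2.1]octanone lactone with dioxolane | CC1=CCC[C@]2(COC(=O)[C@@]34C[C@@H](CC[C@H]32)[C@H](C)C4=O)[C@@H]1[C@H]5COC(C)(C)O5 | intermediate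
19 | C6 aldehyde | CC1=CCC[C@]2(COC(=O)[C@@]34C[C@@H](CC[C@H]32)[C@H](C)C4=O)[C@@H]1C=O | intermediate
20 | trimethylsilyl 2-(trimethylsilyloxy)acetate | C[Si](C)(C)OCC(=O)O[Si](C)(C)C | starting material
21 | C6 bis(carboxymethyl) acetal (dipotassium salt in use) | CC1=CCC[C@]2(COC(=O)[C@@]34C[C@@H](CC[C@H]32)[C@H](C)C4=O)[C@@H]1C(OCC(=O)O)OCC(=O)O | intermediate
22 | ludongnin H | CO[C@H]1OC[C@]2(C)CCC[C@]3(COC(=O)[C@@]45C[C@@H](CC[C@H]43)[C@H](C)C5=O)[C@H]12 | target

## Step count and main risks

Total steps: 15. Longest linear sequence: 13 (steps 3–15 from 5; the two-step preparation of 4 converges at step 5).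

Steps most likely to fail:

1. **Step 15 (proposed new photochemical cyclization).** The alkoxymethyl radical may be reduced before it cyclizes, or close 6-endo. Fallback with known chemistry: convert 21 to its bis-Barton ester (N-hydroxypyridine-2-thione, DCC) and photolyse with Bu3SnH added slowly — the established Barton decarboxylative radical cyclization — then PPTS/MeOH.
2. **Step 5 (first Diels–Alder).** The exo preference of the six-membered dienophile and the facial sense on the diene are both inferred from trends, not from this exact pair. Fallback: use diethyl methylenemalonate as a symmetric dienophile so there is no endo/exo issue, then reduce to the diol (LiAlH4) and let the C6 aldehyde (H5IO6) select the cis CH2OH as a lactol, which defines C10 from C5; a wrong facial sense is corrected by starting from ent-5.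
3. **Step 12 (ring D closure).** The α-keto radical could close 6-endo to the bicyclo[2.2.2]octane or be reduced prematurely. Fallback: Pd(OAc)2-mediated cycloalkenylation of the C15/C16 TBS enol ether of 16 (Toyota–Ihara type) to the bicyclo[3.2.1]octenone, followed by hydrogenation of the ring-C alkene.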